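**Overview**

- Cuts, in retrosynthetic order: the two ester C–O bonds at C8 and C5; the C11=C13 methylene (carried as a dimethylaminomethyl Mannich base); the lactone C12–O6 bond; the C4/C5 cis-diol back to a Z C4=C5 alkene; then the C4=C5 and C9=O π bonds are traded for a C4–C9 σ bond plus a C5 sulfonate; finally C11–C13, C7–C11, C8–C9, C7–C8 and C4–C5.
- Enabling feature: in the ten-membered ring the C9 ketone lies 1,6 across the ring from C4, and the C4 and C5 oxygens are cis as from a Z alkene. The carbocycle is therefore a cis-decalin (ring A = C10, C1, C2, C3, C4, C9; ring B = C4 to C9) opened along its fusion bond C4–C9.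
- Forward order of rings: ring A is bought; ring B is closed on it at C8–C9 by ketyl pinacol coupling; the ten-membered ring appears when the shared C4–C9 bond is cleaved; the γ-lactone is closed last onto O6, before the two acylations and the unmasking of the methylene.
- Stereochemistry: C10 from enantioselective deprotonation of the meso ketone; transient C4 from matched Pd/PHOX allylation and transient C9 from the chair of ring A; C7 (alkylation anti to C10), C8 (hydride delivered from the C9 hydroxyl), C6 and the C5 sulfonate (osmylation trans to the angular methyl) on the rigid decalin; C4 and C5 of the target from C6-hydroxyl-directed syn-dihydroxylation of the Z alkene; the side-chain centre from (R)-2-methylbutanoic acid.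
- Convention: all intermediates carry germacranolide numbering (C14 on C10, C15 on C4, C11 to C13 in the lactone). On the decalins, α is the face of ring B that bears the C4 methyl and the C9 oxygen; β is the opposite face.

Key step: step 17

Assumption: the (R,R)-configured lithium amide is taken to remove the proton that leads to the (R)-enol ether of step 1 (otherwise its antipode is used, nothing else changing), and C11 is carried as an unassigned epimer mixture from step 13 until it becomes sp2 in step 24.

**Route**

Step 1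
Reactants: 1 cis-2,6-dimethylcyclohexanone (meso)
Product: 2 trimethyl{[(6R)-2,6-dimethylcyclohex-1-en-1-yl]oxy}silane
Conditions: (R,R)-bis(1-phenylethyl)amine, n-BuLi, THF, −78 °C; then TMSCl and 1, −95 → −78 °C (in situ quench)
Reagents that add atoms: chlorotrimethylsilane, C[Si](C)(C)Cl
Why: Enantioselective deprotonation with a C2-symmetric chiral lithium amide removes one of the two enantiotopic α-protons of the meso ketone and the enolate is silylated as it forms, which fixes C10 as (R) while the other α-carbon becomes planar.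

Step 2
Reactants: 2 trimethyl{[(6R)-2,6-dimethylcyclohex-1-en-1-yl]oxy}silane; 3 allyl chloroformate
Product: 5 allyl (6R)-2,6-dimethylcyclohex-1-en-1-yl carbonate, via lithium enolate 4 (not isolated)
Conditions: MeLi, THF, 0 °C; then TMEDA, allyl chloroformate, −78 °C
Reagents that add atoms: allyl chloroformate 3, C=CCOC(Cl)=O
Why: MeLi cleaves the Si–O bond to the regiodefined tetrasubstituted lithium enolate, which in the presence of TMEDA is acylated on oxygen by the hard chloroformate (enol carbonate formation) without touching C10.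

Step 3
Reactants: 5 allyl (6R)-2,6-dimethylcyclohex-1-en-1-yl carbonate
Product: 6 (2S,6R)-2-allyl-2,6-dimethylcyclohexanone (methyl groups cis)
Conditions: Pd2(dba)3 (2.5 mol %), (S)-t-Bu-PHOX [(S)-4-tert-butyl-2-(2-diphenylphosphinophenyl)-4,5-dihydrooxazole] (6 mol %), THF, 25 °C
Reagents that add atoms: none
Why: In this decarboxylative asymmetric allylic alkylation (Tsuji allylation), zerovalent palladium ionises the allyl carbonate, CO2 is lost and the allylpalladium enolate recombines at C4 under control of the (S)-ligand, reinforced by delivery anti to the pseudo-axial C10 methyl, so C4 should be set (S) with the methyls cis while the minor enantiomer of 5 is diverted into the separable trans diastereomer.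

Step 4
Reactants: 6 (2S,6R)-2-allyl-2,6-dimethylcyclohexanone
Product: 7 4-[(1S,3R)-1,3-dimethyl-2-oxocyclohexyl]butanal
Conditions: Rh(acac)(CO)2 (1 mol %), Xantphos (2 mol %), CO/H2 (1:1, 10 bar), toluene, 70 °C
Reagents that add atoms: carbon monoxide, [C-]#[O+]
Why: Rhodium-catalysed hydroformylation with the wide-bite-angle diphosphine places the formyl group on the terminal carbon of the monosubstituted alkene (linear selectivity), which adds C8 and leaves the hindered ketone and C10 alone.

Step 5
Reactants: 7 4-[(1S,3R)-1,3-dimethyl-2-oxocyclohexyl]butanal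
Product: 8 (1S,4aS,8R,8aR)-4a,8-dimethyldecahydronaphthalene-1,8a-diol (cis-fused; 8α,9α-diol)
Conditions: SmI2 (2.3 equiv), t-BuOH (2 equiv), THF, −78 → 0 °C
Reagents that add atoms: none
Why: In this SmI2 ketyl–carbonyl (pinacol) cyclisation the aldehyde ketyl adds to the ketone inside a samarium chelate to close ring B at C8–C9 as the cis-diol, and because the C4 chain is axial on the ring-A chair that keeps both methyls equatorial it can reach C9 only from the equatorial direction, so the fusion should be cis with the C9 hydroxyl on the face of the C4 methyl.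

Step 6
Reactants: 8 cis-fused 8α,9α-diol
Product: 9 (4aS,8R,8aR)-8a-hydroxy-4a,8-dimethyloctahydronaphthalen-1(2H)-one (cis-fused ketol: C8 ketone and C9α hydroxyl)
Conditions: (COCl)2, DMSO, CH2Cl2, −78 °C; Et3N, −78 → 0 °C
Reagents that add atoms: none
Why: Swern oxidation converts only the secondary C8 carbinol, the tertiary C9 hydroxyl having no carbinol hydrogen, and activated DMSO does not cleave the glycol, so either C8 epimer of 8 would converge on the same ketol.

Step 7
Reactants: 9 cis-fused ketol
Product: 10 bis(trimethylsilyl) derivative of 9 (9α-silyl ether plus C7=C8 silyl enol ether)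
Conditions: TMSOTf (2.4 equiv), Et3N, CH2Cl2, 0 °C
Reagents that add atoms: trimethylsilyl trifluoromethanesulfonate, C[Si](C)(C)OS(=O)(=O)C(F)(F)F
Why: Soft enolisation and silylation with the silyl triflate cap the tertiary alcohol and give the only possible silyl enol ether, since C9 carries no hydrogen and enolisation can run toward C7 alone.

Step 8
Reactants: 10 bis(trimethylsilyl) derivative of 9
Product: 11 9α-trimethylsilyloxy-4α,10α-dimethyl-cis-decal-6-en-8-one
Conditions: Pd(OAc)2 (1.05 equiv), MeCN, 25 °C
Reagents that add atoms: none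
Why: Saegusa–Ito dehydrogenation, in which divalent palladium adds to the silyl enol ether at C7 and β-hydride elimination from C6 gives the C6=C7 enone.

Step 9
Reactants: 11 9α-trimethylsilyloxy-cis-decal-6-en-8-one; 12 tert-butyl bromoacetate
Product: 14 7α-(tert-butoxycarbonylmethyl)-9α-trimethylsilyloxy-cis-decal-5-en-8-one, via lithium dienolate 13 (not isolated)
Conditions: LiN(i-Pr)2 (1.05 equiv), THF, −78 °C; DMPU, BrCH2CO2t-Bu, −78 → −40 °C; AcOH quench at −78 °C
Reagents that add atoms: tert-butyl bromoacetate 12, CC(C)(C)OC(=O)CBr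
Why: Deconjugative α-alkylation of an enone: with C9 quaternary the only acidic position is γ (C5), the extended dienolate reacts at its α-carbon C7, and the electrophile should enter from the α face away from C10 (axial on the β face of ring B), which sets C7 with the acetate arm α and moves the alkene to C5=C6.

Step 10
Reactants: 14 7α-(tert-butoxycarbonylmethyl)-9α-trimethylsilyloxy-cis-decal-5-en-8-one
Product: 15 7α-(tert-butoxycarbonylmethyl)-9α-hydroxy-4α,10α-dimethyl-cis-decal-5-en-8-one
Conditions: HF·pyridine, pyridine, THF, 0 °C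
Reagents that add atoms: none
Why: Buffered fluoride desilylation removes the hindered tertiary trimethylsilyl ether under non-basic conditions, so the β,γ-unsaturated ketone is not drawn into conjugation and C7 keeps its configuration.

Step 11
Reactants: 15 β,γ-unsaturated ketol
Product: 16 7α-(tert-butoxycarbonylmethyl)-cis-decal-5-ene-8β,9α-diol
Conditions: Me4NBH(OAc)3, MeCN/AcOH (1:1), −30 → 0 °C
Reagents that add atoms: none
Why: Hydroxyl-directed (Evans–Saksena) reduction: the C9 hydroxyl exchanges onto boron and the tethered hydride reaches C8 from the α face, which should give the 8β-alcohol trans to the C9 hydroxyl, while the ester and the alkene are inert to triacetoxyborohydride.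

Step 12
Reactants: 16 8β,9α-diol
Product: 17 8β-tert-butyldimethylsilyl ether of 16
Conditions: TBSOTf (1.1 equiv), 2,6-lutidine, CH2Cl2, −78 → −40 °C
Reagents that add atoms: tert-butyldimethylsilyl trifluoromethanesulfonate, CC(C)(C)[Si](C)(C)OS(=O)(=O)C(F)(F)F
Why: Low-temperature silylation with the triflate takes the secondary C8 hydroxyl and leaves the fully substituted C9 hydroxyl free as the later fragmentation trigger, and the silyl ether also blocks any lactonisation onto O8.

Step 13
Reactants: 17 8β-silyl ether
Product: 19 C11-dimethylaminomethyl derivative of 17 (Mannich base), via dilithium alkoxide enolate 18 (not isolated)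
Conditions: LiN(i-Pr)2 (2.2 equiv), THF, −78 °C; Me2N=CH2 I (Eschenmoser's salt), −78 → 0 °C; H2O
Reagents that add atoms: N,N-dimethylmethyleneiminium iodide, C=[N+](C)C.[I-]
Why: Ester-enolate Mannich reaction in which two equivalents of base give the alkoxide–enolate and the iminium salt aminomethylates C11, adding C13 as a masked methylene that tolerates every later step.

Step 14
Reactants: 19 Mannich base with C5=C6 alkene
Product: 20 5β,6β-diol of 19
Conditions: OsO4 (5 mol %), NMO, acetone/H2O, 25 °C; aq. Na2SO3
Reagents that add atoms: osmium tetroxide (catalytic oxygen carrier), O=[Os](=O)(=O)=O; N-methylmorpholine N-oxide, C[N+]1([O-])CCOCC1; water, O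
Why: Upjohn syn-dihydroxylation, in which osmium is expected on the β face because both allylic carbons turn their carbon substituents (the pseudo-axial C4 methyl and the C7 side chain) to the α face, so C5 and C6 are set together with both oxygens β and trans to the angular methyl.

Step 15
Reactants: 20 5β,6β-diol
Product: 21 6β-triethylsilyl ether of 20
Conditions: TESCl (1.1 equiv), imidazole, CH2Cl2, −20 °C
Reagents that add atoms: chlorotriethylsilane, CC[Si](Cl)(CC)CC
Why: Selective silylation, since the equatorial C6 hydroxyl should react far faster than the axial neopentyl C5 hydroxyl that is syn-axial to C10, and the tertiary C9 hydroxyl is inert.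

Step 16
Reactants: 21 6β-triethylsilyl ether
Product: 22 5β-methanesulfonate of 21
Conditions: MsCl, Et3N, CH2Cl2, −10 °C
Reagents that add atoms: methanesulfonyl chloride, CS(=O)(=O)Cl
Why: Sulfonylation through sulfene, which is small enough to reach the hindered secondary C5 hydroxyl, while the tertiary C9 hydroxyl does not react under these conditions.

Step 17
Reactants: 22 5β-methanesulfonate (cis-decal-9α-ol)
Product: 24 (4Z)-cyclodec-4-en-9-one 6-triethylsilyl 8-tert-butyldimethylsilyl diether (Mannich base), via potassium C9-alkoxide 23 (not isolated)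
Conditions: KN(SiMe3)2 (0.98 equiv, slow addition), THF, −78 → 0 °C; pH 7 buffer
Reagents that add atoms: none
Why: Deprotonation of the tertiary C9 hydroxyl gives the potassium alkoxide, whose lone pair pushes into the C4–C9 ring-fusion bond as that bond breaks, the C9=O and C4=C5 π bonds form and methanesulfonate leaves C5 in one concerted step; this is the Wharton variant of the Grob fragmentation of a cyclic 1,3-diol monosulfonate, the established way from decalin-1,3-diol monosulfonates to cyclodec-5-enones. No ring is closed: the bicyclo[4.4.0]decane is opened along its shared bond into the ten-membered carbocycle, and no stereocentre is created, C6, C7, C8 and C10 being untouched while C4, C5 and C9 become planar. The one new stereo-element, the C4=C5 geometry, is fixed by the anti-periplanar arrangement of the C4–C9 and C5–O bonds together with the trans relation between the 5β-sulfonate and the 4α-methyl on the cis-fused decalol, which leaves C3 and C6 on the same side (Z). That alignment is not present in the chair–chair ground state, where the sulfonate is axial, but should be reached in a twist-boat of ring B (C5 and C8 tipped toward the α face, only hydrogens as flagpoles), fed by release of the syn-axial contact between the sulfonate and C10 and of the gauche crowding of the three contiguous equatorial groups at C6, C7 and C8. Fragmentation should win over elimination, oxetane closure and epimerisation because C4 is quaternary, the equatorial C9 oxygen points away from the rear of C5, no base is present beyond a slight deficit of the amide, and the mixture is buffered as soon as the ketone has formed.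

Step 18
Reactants: 24 (4Z)-cyclodecenone disilyl ether
Product: 25 C6 alcohol of 24 (8-silyl ether kept)
Conditions: HF·pyridine, pyridine, THF, 0 °C
Reagents that add atoms: none
Why: Selective desilylation, the secondary allylic triethylsilyl ether being cleaved much faster than the hindered tert-butyldimethylsilyl ether at C8, under mildly acidic conditions that do not enolise the ketone.

Step 19
Reactants: 25 (4Z)-allylic alcohol
Product: 27 4,5,6-triol tert-butyl ester (8-silyl ether), via TMEDA-bound osmate ester 26 (not isolated)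
Conditions: OsO4 (1.05 equiv), TMEDA (1.1 equiv), CH2Cl2, −78 °C; then ethylenediamine, 25 °C
Reagents that add atoms: osmium tetroxide, O=[Os](=O)(=O)=O
Why: Hydroxyl-directed dihydroxylation, in which the OsO4·TMEDA complex is hydrogen-bonded by the C6 hydroxyl and adds suprafacially to the alkene face syn to it, a face that is also the outer one of the ring once H6 eclipses the Z alkene to avoid allylic strain with C3, so C4 (S) and C5 (R) should be set together before the osmate is released by ligand exchange.

Step 20
Reactants: 27 4,5,6-triol tert-butyl ester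
Product: 29 4,5-dihydroxy-6,12-lactone (Mannich base with 8-silyl ether), via 4,5,6-trihydroxy acid 28 (not isolated)
Conditions: 85% aq. H3PO4, toluene, 25 °C; NaHCO3 work-up
Reagents that add atoms: none
Why: Aqueous phosphoric acid cleaves the tert-butyl ester by alkyl–oxygen fission while sparing the tert-butyldimethylsilyl ether, and the γ-hydroxy acid then closes the five-membered lactone onto O6 under the same acid (acid-catalysed lactonisation), O8 being silylated and the six-membered alternative onto O5 being slower.

Step 21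
Reactants: 29 4,5-dihydroxy-6,12-lactone; 30 isobutyryl chloride
Product: 31 5-isobutyrate of 29
Conditions: i-PrCOCl, pyridine, DMAP (cat.), CH2Cl2, 0 °C
Reagents that add atoms: isobutyryl chloride 30, CC(C)C(Cl)=O
Why: DMAP-catalysed acylation esterifies the only secondary hydroxyl, at C5, the tertiary C4 hydroxyl being unreactive under these conditions.

Step 22
Reactants: 31 5-isobutyrate 8-silyl ether
Product: 32 8-hydroxy 5-isobutyrate (Mannich base)
Conditions: HF·pyridine, THF, 0 → 25 °C
Reagents that add atoms: none
Why: Fluoride desilylation under acidic conditions frees the C8 hydroxyl without the basic medium that could epimerise the α-ketol, shift the lactone to O8 or move the C5 ester.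

Step 23
Reactants: 32 8-hydroxy 5-isobutyrate; 33 (R)-2-methylbutanoic acid
Product: 34 8-[(R)-2-methylbutanoate] of 32 (Mannich base of the target)
Conditions: EDC·HCl, DMAP (cat.), CH2Cl2, 0 °C
Reagents that add atoms: (R)-2-methylbutanoic acid 33, CC[C@@H](C)C(=O)O
Why: Steglich esterification at 0 °C acylates the remaining secondary hydroxyl with the (R)-acid, whose purely alkyl-substituted α-centre is not expected to racemise, while the tertiary C4 hydroxyl stays free.

Step 24
Reactants: 34 Mannich base of the target
Product: 36 CNP0071420.1, via trimethylammonium iodide 35 (not isolated)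
Conditions: MeI, MeCN, 25 °C; then sat. aq. NaHCO3, EtOAc, 25 °C
Reagents that add atoms: none
Why: Exhaustive N-methylation followed by bicarbonate-induced β-elimination of trimethylamine (the standard unveiling of an α-methylene lactone from its Mannich base) removes the C11 stereocentre under conditions mild enough to leave the esters, the ketone and the C8 and C10 centres untouched.

**Compound list**

1 | cis-2,6-dimethylcyclohexanone (meso) | C[C@@H]1CCC[C@H](C)C1=O | starting material
2 | trimethyl{[(6R)-2,6-dimethylcyclohex-1-en-1-yl]oxy}silane | C[C@@H]1CCCC(C)=C1O[Si](C)(C)C | intermediate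
3 | allyl chloroformate | C=CCOC(Cl)=O | starting material
4 | lithium (6R)-2,6-dimethylcyclohex-1-en-1-olate | [Li+].C[C@@H]1CCCC(C)=C1[O-] | intermediate
5 | allyl (6R)-2,6-dimethylcyclohex-1-en-1-yl carbonate | C[C@@H]1CCCC(C)=C1OC(=O)OCC=C | intermediate
6 | (2S,6R)-2-allyl-2,6-dimethylcyclohexanone (methyls cis) | C[C@@H]1CCC[C@@](C)(CC=C)C1=O | intermediate
7 | 4-[(1S,3R)-1,3-dimethyl-2-oxocyclohexyl]butanal | C[C@@H]1CCC[C@@](C)(CCCC=O)C1=O | intermediate
8 | (1S,4aS,8R,8aR)-4a,8-dimethyldecahydronaphthalene-1,8a-diol (cis-fused; 8α,9α-diol) | C[C@@H]1CCC[C@@]2(C)CCC[C@H](O)[C@@]12O | intermediate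
9 | (4aS,8R,8aR)-8a-hydroxy-4a,8-dimethyloctahydronaphthalen-1(2H)-one (cis-fused; C8 ketone, C9α hydroxyl) | C[C@@H]1CCC[C@@]2(C)CCCC(=O)[C@@]12O | intermediate
10 | 9α-O-trimethylsilyl C7=C8 trimethylsilyl enol ether of 9 | C[C@@H]1CCC[C@@]2(C)CCC=C(O[Si](C)(C)C)[C@@]12O[Si](C)(C)C | intermediate
11 | 9α-trimethylsilyloxy-4α,10α-dimethyl-cis-decal-6-en-8-one | C[C@@H]1CCC[C@@]2(C)CC=CC(=O)[C@@]12O[Si](C)(C)C | intermediate
12 | tert-butyl bromoacetate | CC(C)(C)OC(=O)CBr | starting material
13 | lithium 5,7-dienolate of 11 (C5=C6–C7=C8–OLi) | [Li+].C[C@@H]1CCC[C@@]2(C)C=CC=C([O-])[C@@]12O[Si](C)(C)C | intermediate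
14 | 7α-(tert-butoxycarbonylmethyl)-9α-trimethylsilyloxy-4α,10α-dimethyl-cis-decal-5-en-8-one | C[C@@H]1CCC[C@@]2(C)C=C[C@H](CC(=O)OC(C)(C)C)C(=O)[C@@]12O[Si](C)(C)C | intermediate
15 | 7α-(tert-butoxycarbonylmethyl)-9α-hydroxy-4α,10α-dimethyl-cis-decal-5-en-8-one | C[C@@H]1CCC[C@@]2(C)C=C[C@H](CC(=O)OC(C)(C)C)C(=O)[C@@]12O | intermediate
16 | 7α-(tert-butoxycarbonylmethyl)-4α,10α-dimethyl-cis-decal-5-ene-8β,9α-diol | C[C@@H]1CCC[C@@]2(C)C=C[C@H](CC(=O)OC(C)(C)C)[C@@H](O)[C@@]12O | intermediate
17 | 8β-tert-butyldimethylsilyl ether of 16 | C[C@@H]1CCC[C@@]2(C)C=C[C@H](CC(=O)OC(C)(C)C)[C@@H](O[Si](C)(C)C(C)(C)C)[C@@]12O | intermediate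
18 | dilithium C9-alkoxide ester enolate of 17 | [Li+].[Li+].C[C@@H]1CCC[C@@]2(C)C=C[C@H](C=C([O-])OC(C)(C)C)[C@@H](O[Si](C)(C)C(C)(C)C)[C@@]12[O-] | intermediate
19 | Mannich base: 17 with CH2NMe2 on C11 (C11 epimers) | C[C@@H]1CCC[C@@]2(C)C=C[C@H](C(CN(C)C)C(=O)OC(C)(C)C)[C@@H](O[Si](C)(C)C(C)(C)C)[C@@]12O | intermediate
20 | 5β,6β-diol of 19 (5β,6β,9α-triol 8β-silyl ether) | C[C@@H]1CCC[C@@]2(C)[C@@H](O)[C@@H](O)[C@H](C(CN(C)C)C(=O)OC(C)(C)C)[C@@H](O[Si](C)(C)C(C)(C)C)[C@@]12O | intermediate
21 | 6β-triethylsilyl ether of 20 | C[C@@H]1CCC[C@@]2(C)[C@@H](O)[C@@H](O[Si](CC)(CC)CC)[C@H](C(CN(C)C)C(=O)OC(C)(C)C)[C@@H](O[Si](C)(C)C(C)(C)C)[C@@]12O | intermediate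
22 | 5β-methanesulfonate of 21 (cis-decal-9α-ol; sulfonate trans to the C4 methyl) | C[C@@H]1CCC[C@@]2(C)[C@@H](OS(C)(=O)=O)[C@@H](O[Si](CC)(CC)CC)[C@H](C(CN(C)C)C(=O)OC(C)(C)C)[C@@H](O[Si](C)(C)C(C)(C)C)[C@@]12O | intermediate
23 | potassium C9-alkoxide of 22 | [K+].C[C@@H]1CCC[C@@]2(C)[C@@H](OS(C)(=O)=O)[C@@H](O[Si](CC)(CC)CC)[C@H](C(CN(C)C)C(=O)OC(C)(C)C)[C@@H](O[Si](C)(C)C(C)(C)C)[C@@]12[O-] | intermediate
24 | (4Z)-4,10-dimethyl-6-triethylsilyloxy-8-tert-butyldimethylsilyloxy-7-[1-(tert-butoxycarbonyl)-2-(dimethylamino)ethyl]cyclodec-4-en-9-one (germacrane numbering) | C[C@@H]1CCC/C(C)=C\[C@@H](O[Si](CC)(CC)CC)[C@H](C(CN(C)C)C(=O)OC(C)(C)C)[C@@H](O[Si](C)(C)C(C)(C)C)C1=O | intermediate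
25 | C6 alcohol of 24 | C[C@@H]1CCC/C(C)=C\[C@@H](O)[C@H](C(CN(C)C)C(=O)OC(C)(C)C)[C@@H](O[Si](C)(C)C(C)(C)C)C1=O | intermediate
26 | TMEDA-bound cyclic osmate ester across C4 and C5 of 25 | C[C@@H]1CCC[C@]2(C)O[Os](=O)(=O)O[C@@H]2[C@@H](O)[C@H](C(CN(C)C)C(=O)OC(C)(C)C)[C@@H](O[Si](C)(C)C(C)(C)C)C1=O.CN(C)CCN(C)C | intermediate
27 | 4,5,6-triol tert-butyl ester (8-silyl ether, 9-ketone) | C[C@@H]1CCC[C@](C)(O)[C@H](O)[C@@H](O)[C@H](C(CN(C)C)C(=O)OC(C)(C)C)[C@@H](O[Si](C)(C)C(C)(C)C)C1=O | intermediate
28 | 4,5,6-trihydroxy acid from 27 | C[C@@H]1CCC[C@](C)(O)[C@H](O)[C@@H](O)[C@H](C(CN(C)C)C(=O)O)[C@@H](O[Si](C)(C)C(C)(C)C)C1=O | intermediate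
29 | 4,5-dihydroxy-8-tert-butyldimethylsilyloxy-13-dimethylamino-9-oxogermacran-12,6-olide | C[C@@H]1CCC[C@](C)(O)[C@H](O)[C@H]2OC(=O)C(CN(C)C)[C@@H]2[C@@H](O[Si](C)(C)C(C)(C)C)C1=O | intermediate
30 | isobutyryl chloride | CC(C)C(Cl)=O | starting material
31 | 5-isobutyrate of 29 | C[C@@H]1CCC[C@](C)(O)[C@H](OC(=O)C(C)C)[C@H]2OC(=O)C(CN(C)C)[C@@H]2[C@@H](O[Si](C)(C)C(C)(C)C)C1=O | intermediate
32 | 8-hydroxy 5-isobutyrate (13-dimethylamino lactone) | C[C@@H]1CCC[C@](C)(O)[C@H](OC(=O)C(C)C)[C@H]2OC(=O)C(CN(C)C)[C@@H]2[C@@H](O)C1=O | intermediate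
33 | (R)-2-methylbutanoic acid | CC[C@@H](C)C(=O)O | starting material
34 | 8-[(R)-2-methylbutanoate] 5-isobutyrate (13-dimethylamino lactone) | C[C@@H]1CCC[C@](C)(O)[C@H](OC(=O)C(C)C)[C@H]2OC(=O)C(CN(C)C)[C@@H]2[C@@H](OC(=O)[C@H](C)CC)C1=O | intermediate
35 | 13-trimethylammonium iodide of 34 | [I-].C[C@@H]1CCC[C@](C)(O)[C@H](OC(=O)C(C)C)[C@H]2OC(=O)C(C[N+](C)(C)C)[C@@H]2[C@@H](OC(=O)[C@H](C)CC)C1=O | intermediate
36 | CNP0071420.1, (4S,5R,6S,7S,8R,10R)-4-hydroxy-5-isobutyryloxy-8-[(R)-2-methylbutanoyloxy]-9-oxogermacr-11(13)-en-12,6-olide | C=C1C(=O)O[C@H]2[C@H]1[C@@H](OC(=O)[C@H](C)CC)C(=O)[C@H](C)CCC[C@](C)(O)[C@@H]2OC(=O)C(C)C | target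

**Step count and risks**

Total step count: 24. Longest linear sequence: 24 steps (1 to 36).

The three steps most likely to fail:

1. Step 17 (fragmentation). The twist of ring B that brings the C5–O bond anti to C4–C9 may be reached too slowly. The alkoxide would then be lost to silyl transfer from O8, to intermolecular elimination toward C6, or to enolisation of the product ketone with loss of the C8 or C10 configuration.
 Fallback (from 21, back at 27): the geometry problem is removed by inverting C5 and accepting the E alkene. The axial 5β-hydroxyl of 21 is oxidised (SO3·pyridine, DMSO, i-Pr2NEt) to the C5 ketone F1. Equilibrating Meerwein–Ponndorf–Verley reduction (Al(Oi-Pr)3, i-PrOH) should return the equatorial 5α-alcohol F2, which is free of the syn-axial contact with C10. MsCl/Et3N gives the 5α-methanesulfonate F3, whose C5–O bond is anti to C4–C9 already in the chair–chair ground state. KN(SiMe3)2 then opens it to the (4E)-cyclodecenone F4. HF·pyridine frees the C6 hydroxyl to give the (4E)-allylic alcohol F5. m-CPBA on the trifluoroacetate salt of the amine epoxidises syn to that hydroxyl from the outer face to the 4,5-epoxide F6. Dilute aqueous HClO4 opens the epoxide at tertiary C4 with inversion; because anti addition to the E alkene equals syn addition to the Z alkene, this gives triol 27.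

2. Step 14 (first osmylation). Facial selectivity may be poor or inverted. The β face needed is the concave one and is shielded by axial C10, while the α face is shielded by the C4 methyl, so osmium may add α or unselectively.
 Fallback (from 17, back at 21): the cis-diol is delivered by the iodonium/acetoxonium route, which places both oxygens on the face opposite to the one a bulky electrophile chooses, and is run before the amine is present. Woodward cis-hydroxylation of 17 (I2, AgOAc, wet AcOH) should give the 5β-acetoxy-6β-alcohol F7. K2CO3/MeOH gives the 5β,6β-diol F8. TESCl/imidazole gives the 6β-triethylsilyl ether F9. The ester-enolate Mannich reaction (LiN(i-Pr)2 in excess, then Me2N=CH2 I) then gives 21.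

3. Step 19 (directed osmylation on the ten-membered ring). The directing hydrogen bond may be lost, for example through a transannular hemiketal between O6 and C9 or through competing coordination of osmium by the side-chain amine. Facial control would then erode and over-oxidation could follow.
 Fallback (from 25, back at 29): control is moved from hydrogen-bond delivery to the shape of the bicyclic lactone. Aqueous H3PO4 first converts 25 into the (4Z)-alkene 6,12-lactone F10. On this trans-fused lactone the alkene should be open only on its outer face, which is the face syn to O6, so catalytic OsO4/NMO is expected to give 29 directly.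

Further compounds
F1 | step 17 | C5 ketone from 21 (6β-triethylsilyloxy, 8β-tert-butyldimethylsilyloxy, 9α-hydroxy) | C[C@@H]1CCC[C@@]2(C)C(=O)[C@@H](O[Si](CC)(CC)CC)[C@H](C(CN(C)C)C(=O)OC(C)(C)C)[C@@H](O[Si](C)(C)C(C)(C)C)[C@@]12O
F2 | step 17 | 5α-alcohol (C5 epimer of 21) | C[C@@H]1CCC[C@@]2(C)[C@H](O)[C@@H](O[Si](CC)(CC)CC)[C@H](C(CN(C)C)C(=O)OC(C)(C)C)[C@@H](O[Si](C)(C)C(C)(C)C)[C@@]12O
F3 | step 17 | 5α-methanesulfonate (C5 epimer of 22) | C[C@@H]1CCC[C@@]2(C)[C@H](OS(C)(=O)=O)[C@@H](O[Si](CC)(CC)CC)[C@H](C(CN(C)C)C(=O)OC(C)(C)C)[C@@H](O[Si](C)(C)C(C)(C)C)[C@@]12O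
F4 | step 17 | (4E)-cyclodecenone (E isomer of 24) | C[C@@H]1CCC/C(C)=C/[C@@H](O[Si](CC)(CC)CC)[C@H](C(CN(C)C)C(=O)OC(C)(C)C)[C@@H](O[Si](C)(C)C(C)(C)C)C1=O
F5 | step 17 | (4E)-allylic alcohol (E isomer of 25) | C[C@@H]1CCC/C(C)=C/[C@@H](O)[C@H](C(CN(C)C)C(=O)OC(C)(C)C)[C@@H](O[Si](C)(C)C(C)(C)C)C1=O
F6 | step 17 | 4,5-epoxide of F5 (oxygen syn to the C6 hydroxyl) | C[C@@H]1CCC[C@@]2(C)O[C@@H]2[C@@H](O)[C@H](C(CN(C)C)C(=O)OC(C)(C)C)[C@@H](O[Si](C)(C)C(C)(C)C)C1=O
F7 | step 14 | 5β-acetoxy-6β-alcohol from 17 | C[C@@H]1CCC[C@@]2(C)[C@@H](OC(C)=O)[C@@H](O)[C@H](CC(=O)OC(C)(C)C)[C@@H](O[Si](C)(C)C(C)(C)C)[C@@]12O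
F8 | step 14 | 5β,6β-diol from 17 (no amine) | C[C@@H]1CCC[C@@]2(C)[C@@H](O)[C@@H](O)[C@H](CC(=O)OC(C)(C)C)[C@@H](O[Si](C)(C)C(C)(C)C)[C@@]12O
F9 | step 14 | 6β-triethylsilyl ether of F8 | C[C@@H]1CCC[C@@]2(C)[C@@H](O)[C@@H](O[Si](CC)(CC)CC)[C@H](CC(=O)OC(C)(C)C)[C@@H](O[Si](C)(C)C(C)(C)C)[C@@]12O
F10 | step 19 | (4Z)-alkene 6,12-lactone (8-silyl ether, Mannich base) | C[C@@H]1CCC/C(C)=C\[C@H]2OC(=O)C(CN(C)C)[C@@H]2[C@@H](O[Si](C)(C)C(C)(C)C)C1=O
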